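**Retrosynthetic overview**
1. Furan ring and the coumarin C-3–aryl bond together: target ⇒ phenyliodonium ylide of the tricyclic 4-hydroxycoumarin (C-3 as an enolonium carbon) + unprotected resorcinol (C-4 as nucleophile); C–C coupling, then dehydrative C–O closure in the same pot.
2. Ylide ⇒ tricyclic 4-hydroxycoumarin + PhI(OAc)2.
3. Pyranone ring: 4-hydroxycoumarin ⇒ o-hydroxyacetophenone + diethyl carbonate.
4. Chroman ring: acetylchromanol ⇒ symmetric 2',6'-dihydroxy-4'-methoxyacetophenone + isoprene (symmetry removes the regiochemical question).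
5. Ring order: ring A (bought) → dimethylchroman → pyranone → furan (ring D bought as resorcinol).

Assumption: the target has no stereocentre (the only substituted sp3 carbon carries two identical methyl groups), so it is achiral and no stereocontrol is needed; 2',6'-dihydroxy-4'-methoxyacetophenone is taken as a catalogue compound.

**Step 1**
Reactants: 1 2',6'-dihydroxy-4'-methoxyacetophenone; 2 isoprene (2-methylbuta-1,3-diene)
Product: 4 acetylchromanol [1-(7-hydroxy-5-methoxy-2,2-dimethyl-3,4-dihydro-2H-chromen-8-yl)ethan-1-one], via C-prenyl phenol 3 (not isolated)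
Conditions: 2 (1.3 equiv), Amberlyst 15 (sulfonic acid resin, H+ form), THF/heptane, 65 °C, sealed tube
Reagents that add atoms: none
Why: Acid-catalysed Friedel–Crafts prenylation at C-3 of symmetric 1 (C-3 and C-5 are equivalent, so only one regioisomer can form) gives 3, whose tertiary cation is trapped by the adjacent phenol (Markovnikov cycloetherification) to the 2,2-dimethylchroman in a net addition with no co-product; no stereocentre is formed.

**Step 2**
Reactants: 4 acetylchromanol
Product: 6 tricyclic 4-hydroxycoumarin [10-hydroxy-5-methoxy-2,2-dimethyl-3,4-dihydro-2H,8H-pyrano[2,3-f]chromen-8-one], via keto ester 5 (not isolated)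
Conditions: NaH (4 equiv), (EtO)2CO (5 equiv), toluene, 110 °C; then 1 M HCl
Reagents that add atoms: diethyl carbonate, CCOC(=O)OCC
Why: Claisen-type C-ethoxycarbonylation of the methyl-ketone enolate gives β-keto ester 5, which lactonises through the ortho-phenoxide (the standard 4-hydroxycoumarin synthesis from o-hydroxyacetophenones); the chroman ether and OMe are inert to NaH, and no stereocentre is formed.

**Step 3**
Reactants: 6 tricyclic 4-hydroxycoumarin
Product: 7 phenyliodonium ylide of 6 [5-methoxy-2,2-dimethyl-8-oxo-9-(phenyliodonio)-3,4-dihydro-2H,8H-pyrano[2,3-f]chromen-10-olate]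
Conditions: PhI(OAc)2 (1.05 equiv), Na2CO3 (2.1 equiv), H2O, 0 °C → rt; filter, wash, dry in the dark
Reagents that add atoms: (diacetoxyiodo)benzene, CC(=O)OI(OC(C)=O)c1ccccc1
Why: Ligand exchange of the 1,3-dicarbonyl enolate at trivalent iodine and loss of acetate gives the stabilised, filterable ylide (standard iodonium ylide formation from cyclic 1,3-dicarbonyls), which turns the natively nucleophilic coumarin C-3 (C-9 of 6) into a latent enolonium carbon; no stereocentre is formed.

**Step 4**
Reactants: 7 phenyliodonium ylide; 8 resorcinol (benzene-1,3-diol)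
Product: 10 target coumestan [9-hydroxy-3-methoxy-6',6'-dimethyl-4',5'-dihydro-6'H-pyrano[2',3':1,2]coumestan; pyran O on coumestan C-1 and CH2 on C-2], via triol 9 (not isolated)
Conditions: 8 (3 equiv), TfOH (10 mol%), HFIP, 0 °C → rt; then 55 °C, same pot
Reagents that add atoms: none
Why: Proposed new method: O-protonation of ylide 7 by TfOH in ionising, non-nucleophilic HFIP gives a 3-(phenyliodonio)-4-hydroxycoumarin, an enolonium equivalent with PhI as leaving group, which the most nucleophilic and least hindered carbon of resorcinol (C-4, ortho and para to the two OH groups) attacks at the α-carbon with loss of PhI and return of the proton, so two natively nucleophilic carbons are joined (closest known reaction types: metal-free α-arylation of hypervalent-iodine enolonium species by electron-rich arenes, acid-triggered nucleophilic substitution of 1,3-dicarbonyl iodonium ylides, and oxidative β-keto ester/phenol benzofuran annulation), after which the same acid dehydrates triol 9 to the aromatic furan as in classical coumestrol syntheses; the OMe blocks any alternative re-closure of the chroman, and no stereocentre has to be set.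

**Compound list**
1 | 2',6'-dihydroxy-4'-methoxyacetophenone | CC(=O)c1c(O)cc(OC)cc1O | starting material
2 | isoprene | C=CC(C)=C | starting material
3 | C-prenyl phenol, formed in situ: 1-[2,6-dihydroxy-4-methoxy-3-(3-methylbut-2-en-1-yl)phenyl]ethan-1-one | CC(=O)c1c(O)cc(OC)c(CC=C(C)C)c1O | intermediate
4 | acetylchromanol: 1-(7-hydroxy-5-methoxy-2,2-dimethyl-3,4-dihydro-2H-chromen-8-yl)ethan-1-one | CC(=O)c1c(O)cc(OC)c2CCC(C)(C)Oc12 | intermediate
5 | keto ester, formed in situ: ethyl 3-(7-hydroxy-5-methoxy-2,2-dimethyl-3,4-dihydro-2H-chromen-8-yl)-3-oxopropanoate | CCOC(=O)CC(=O)c1c(O)cc(OC)c2CCC(C)(C)Oc12 | intermediate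
6 | 10-hydroxy-5-methoxy-2,2-dimethyl-3,4-dihydro-2H,8H-pyrano[2,3-f]chromen-8-one | COc1cc2oc(=O)cc(O)c2c2c1CCC(C)(C)O2 | intermediate
7 | 5-methoxy-2,2-dimethyl-8-oxo-9-(phenyliodonio)-3,4-dihydro-2H,8H-pyrano[2,3-f]chromen-10-olate (iodonium ylide) | COc1cc2oc(=O)c([I+]c3ccccc3)c([O-])c2c2c1CCC(C)(C)O2 | intermediate
8 | resorcinol | Oc1cccc(O)c1 | starting material
9 | triol, formed in situ: 9-(2,4-dihydroxyphenyl)-10-hydroxy-5-methoxy-2,2-dimethyl-3,4-dihydro-2H,8H-pyrano[2,3-f]chromen-8-one | COc1cc2oc(=O)c(-c3ccc(O)cc3O)c(O)c2c2c1CCC(C)(C)O2 | intermediate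
10 | 9-hydroxy-3-methoxy-6',6'-dimethyl-4',5'-dihydro-6'H-pyrano[2',3':1,2]coumestan (CNP0304440.0, achiral) | COc1cc2oc(=O)c3c4ccc(O)cc4oc3c2c2c1CCC(C)(C)O2 | target

**Totals**
Total step count: 4. Longest linear sequence: 4 steps (1 → 4 → 6 → 7 → 10).

**Steps most likely to fail, with fallbacks**

Step 4 is the most at risk. O-attack of resorcinol, attack through C-2 of resorcinol, or 1,4-phenyl migration of the ylide may compete with C-arylation. Fallback: setting out from 7, the carbon–iodine bond of the ylide serves as the electrophile in a Suzuki-type coupling with commercial 2,4-bis(benzyloxy)phenylboronic acid (Pd(P(t-Bu)3)2 5 mol%, a zerovalent palladium catalyst, LiOH·H2O, DME/H2O, rt). This gives 9-[2,4-bis(benzyloxy)phenyl]-10-hydroxy-5-methoxy-2,2-dimethyl-3,4-dihydro-2H,8H-pyrano[2,3-f]chromen-8-one F1. Hydrogenolysis (H2 1 atm, Pd/C, EtOAc/MeOH) removes both benzyl groups and comes back to the route at triol 9, which is closed to 10 with TfOH (10 mol%) in HFIP at 55 °C as in the second stage of step 4.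

Step 1 is next. Bis-annulation on both phenols, isoprene oligomerisation, or stalled conversion are the concerns. Fallback: setting out from 1, a formal [3+3] chromene annulation with 3-methylbut-2-enal (ethylenediammonium diacetate 10 mol%, xylene, 140 °C; aldol-type condensation, then oxa-6π electrocyclisation) gives 1-(7-hydroxy-5-methoxy-2,2-dimethyl-2H-chromen-8-yl)ethan-1-one (alloevodionol) F2. Hydrogenation of its chromene double bond (H2 1 atm, Pd/C, EtOAc, rt) comes back to the route at 4.

Step 3 is third. The very electron-rich coumarin may be over-oxidised by PhI(OAc)2, or the ylide may rearrange to the 3-iodo-4-phenoxy ether on drying. Fallback: setting out from 6, the ylide is bypassed by a cross-dehydrogenative annulation with 3-(benzyloxy)phenol (FeCl3·6H2O 10 mol%, (t-BuO)2 2 equiv, 1,2-dichloroethane, 100 °C). Here the iron-bound, one-electron-oxidised dicarbonyl acts as a transient electrophilic α-carbon toward C-6 of the phenol, and the phenol OH then condenses onto C-10. This gives 9-(benzyloxy)-3-methoxy-6',6'-dimethyl-4',5'-dihydro-6'H-pyrano[2',3':1,2]coumestan F3. Hydrogenolysis (H2 1 atm, Pd/C, EtOAc) comes back to the route at 10.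

**Further compounds**
F1 | step 4 | 9-[2,4-bis(benzyloxy)phenyl]-10-hydroxy-5-methoxy-2,2-dimethyl-3,4-dihydro-2H,8H-pyrano[2,3-f]chromen-8-one | COc1cc2oc(=O)c(-c3ccc(OCc4ccccc4)cc3OCc3ccccc3)c(O)c2c2c1CCC(C)(C)O2
F2 | step 1 | 1-(7-hydroxy-5-methoxy-2,2-dimethyl-2H-chromen-8-yl)ethan-1-one (alloevodionol) | CC(=O)c1c(O)cc(OC)c2C=CC(C)(C)Oc12
F3 | step 3 | 9-(benzyloxy)-3-methoxy-6',6'-dimethyl-4',5'-dihydro-6'H-pyrano[2',3':1,2]coumestan | COc1cc2oc(=O)c3c4ccc(OCc5ccccc5)cc4oc3c2c2c1CCC(C)(C)O2
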